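Remark on the chemistry: the sense of induction known for cinnamyl carbonates with heteroatom nucleophiles under iridium–phosphoramidite catalysis is assumed to hold here, so the (Sa,Sc,Sc) ligand is taken to give the (S) ether. Ring B is symmetric apart from its two chains, so it does not matter which ortho position carries iodine. No structural error was found in the key-step precursor or product; both are used unchanged as 11 and 12.

## Structural features

The target is a (2S)-flavanone: a 5,7-dihydroxylated benzene ring A is fused to dihydropyranone ring C (O1, C2, C3, C4, C4a, C8a), and C2 carries aryl ring B. Ring B is 1,3,4,5-tetrasubstituted: the 4'-methoxy group is flanked by a (Z)-3-hydroxy-3-methylbut-1-enyl chain at C3' and a prenyl group at C5'. C2 is the only stereocentre, so no neighbouring centre can relay configuration; it is benzylic, bears the ring oxygen and lies β to the C4 ketone, so base or heat can open ring C by retro-oxa-Michael elimination and erase it. The fragile groups are the tertiary, styrene-conjugated allylic alcohol (ionisation and dehydration in acid, Z to E drift), the prenyl alkene and the electron-rich free phenols. The real difficulty is twofold: to set C2 by a catalyst-controlled step and keep it through ring closure, and to attach two different carbon chains at the two ortho positions of a hindered anisole. The key step exploits the fact that C3 and C4 are the only carbons between C4a of ring A and C2. C4 can arrive as the carbonyl carbon of an acetophenone on ring A (as its silyl enol ether) and C3 as the inner carbon of a vinyl group on C2, so that alkene metathesis joins them as C3=C4 and closes ring C. Iodine and bromine at C3' and C5' stand in for the two chains until ring C is closed, so the metathesis substrate holds only the two alkenes that must react.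

## Logic of the disconnections

19 to 18: the two phenolic O–H bonds are traced back to O–Si bonds. The phenols stay masked through all metal-catalysed steps, which gives a lipophilic, non-acidic intermediate. The forward step must be neither basic enough to open ring C nor acidic enough to ionise the carbinol.

18 to 17: the cis C=C is traced back to a C≡C bond. The geometry problem becomes the syn addition of one molecule of hydrogen. The forward step must stop at the alkene and leave the prenyl group alone.

17 to 15 and 16: the aryl–CH2 bond at C5' is cut. This removes the second alkene from every earlier intermediate. The forward coupling must transfer the allyl unit through its CH2 end at a flanked C–Br bond under neutral conditions.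

15 to 13 and 14: the aryl–C(sp) bond at C3' is cut. The whole carbinol chain comes from one commercial alkyne. The forward coupling must react at C–I and not at C–Br.

13 to 12: the C4 ketone and one C3–H are traced back to the cyclic silyl enol ether. This reveals the C3=C4 alkene that metathesis can make. The forward hydrolysis must spare the aryl silyl ethers and the C2–O1 bond.

12 to 11: the C3=C4 bond is cut. This is the one cut that separates ring A and the C2 unit into an aryl methyl ketone derivative and an allylic aryl ether, and it opens ring C without touching C2. The forward step must cyclise in a congested setting and beat dimerisation.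

11 to 10: the enol O–Si bond is cut. The forward step must silylate the only enolisable side without ionising the 1-arylallyl ether.

10 to 6 and 8 (through 9): the C2–O1 bond is cut. The stereocentre is created in this bond-forming event from two achiral fragments of similar size, which makes the route convergent. The forward step needs branched regioselectivity and face control with a chelated, weakly nucleophilic phenoxide.

8 to 7: two O–Si bonds are cut. The two ortho hydroxyls of 7 are equivalent, so only the number of silyl groups needs control.

6 to 5 to 4 to 3: the carbonate C–O bond, the ester oxidation level and the C=C bond are removed in turn, a two-carbon homologation of the aldehyde. The forward olefination must give the E alkene.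

3 to 2 to 1: the O–CH3 bond and then the C–I bond are cut. The forward iodination must go once, at the free position ortho to the hydroxyl.

## Other disconnections considered

Alternative 1: The cut lies inside ring B. The aryl–CH2 bond of the prenyl group, the aryl–CH= bond and the cis alkene are traced to a coumarin, whose lactone ring stores the cis geometry and whose ring oxygen becomes the 4'-oxygen. In the forward sense, heating aryl ether A2 with an ester-stabilised phosphorus ylide should give coumarin A1 by aromatic Claisen shift of the dimethylallyl group to the free ortho carbon, Wittig olefination and lactonisation. Double methyl addition would then open the lactone to the Z-carbinol phenol A3, O-methylation would complete the ring B pattern, and the bromine para to oxygen would become C1'.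
- In favour: the Z geometry is enforced by a ring, which is better than a semihydrogenation that can over-reduce or isomerise. The prenyl group arrives without tin and without halogen differentiation. Three bonds form in one flask against one in the chosen key step.
- Against: A3 has a phenol held cis to a tertiary allylic alcohol and is set up for cyclodehydration, so methylation would have to win that race. The acid-labile carbinol and the prenyl alkene would then be carried through every later step.
- Comparison: this plan says nothing about ring C or C2. If its aryl bromide were fed into the chosen etherification and metathesis, ring B would be more electron-rich (easier benzylic ionisation) and would hold two extra alkenes. On mechanism it is the more elegant cascade. On structure it solves the smaller problem. On step count no saving is expected, because A2 itself needs two steps and the stereocentre still needs its own sequence.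

Alternative 2: The cut is the C4a–C5 bond, with ring A built last. The forward key step is thermolysis of dioxinone A5: cycloreversion gives an acylketene, its enol is a dienylketene, 6π-electrocyclisation joins C5 to C4a and tautomerisation should give flavanone A4.
- In favour: ring A appears with both phenols free, so no silylation or desilylation is needed. This is better than the chosen plan on protecting-group economy, and the end game from A4 could be two steps shorter. No deactivated phenoxide has to act as a nucleophile, and the cascade is neutral.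
- Against: A5 is an enantioenriched 2-aryl-2,3-dihydropyran-4-one with a dioxinone side arm. Making it needs an asymmetric pyranone synthesis on the hindered dihalogenated aldehyde 3 plus a dioxinone dienolate acylation, which is more C–C chemistry than the four steps from 6 and 8 to 12. C2 would sit β to a vinylogous ester and then, in A4, next to free phenols at about 110 °C, where reversible ring opening threatens its configuration. The acylketene could also be lost to intermolecular capture.
- Comparison: the halogen logic and the late couplings are the same, so on ring B the two plans are equal. The chosen plan fixes C2 under mild catalyst control and never heats it in an unprotected form.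

Alternative 3: The cuts are C4a–C4, C4–C3 and O1–C2. The forward key step is a palladium-catalysed carbonylative three-component coupling of iodophenol A7 and arylacetylene A8 to an ortho-hydroxyaryl ynone, which should close 6-endo to flavone A6.
- In favour: it is the most convergent of the four. It forms three bonds and ring C in one operation, and the prenyl group is in place before the core is built. On bond economy and convergence it is better than the chosen plan.
- Against: A6 is a flavone, so C2 is planar. The target would then need an enantioselective 1,4-reduction of a 2-arylchromone beside a prenyl alkene and an aryl bromide, with over-reduction of the ketone as a further risk. Closure in the 5-exo mode competes. The methoxymethyl ethers need acid for removal, which is at odds with the tertiary allylic alcohol.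
- Comparison: A8 needs its own prenylation and alkynylation, so the total step count is at best equal. The chosen plan creates C2 in a C–O bond-forming step with a well-understood stereochemical model, which is why it is preferred.

Key step: step 9

## Route

Step 1
Reactants: 1 3-bromo-4-hydroxybenzaldehyde
Product: 2 3-bromo-4-hydroxy-5-iodobenzaldehyde
Conditions: NIS, TsOH·H2O (cat.), MeCN, rt
Reagents that add atoms: N-iodosuccinimide, O=C1CCC(=O)N1I
Why: Electrophilic aromatic iodination; the hydroxyl directs to its only free ortho carbon and the formyl group is meta-directing to the same carbon, so a single mono-iodide should form.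

Step 2
Reactants: 2 3-bromo-4-hydroxy-5-iodobenzaldehyde
Product: 3 3-bromo-5-iodo-4-methoxybenzaldehyde
Conditions: MeI, K2CO3, DMF, rt
Reagents that add atoms: iodomethane, CI
Why: Williamson O-methylation; the 2,6-dihalophenol is acidic and its phenoxide, though flanked, is alkylated readily by the small electrophile.

Step 3
Reactants: 3 3-bromo-5-iodo-4-methoxybenzaldehyde
Product: 4 ethyl (2E)-3-(3-bromo-5-iodo-4-methoxyphenyl)prop-2-enoate
Conditions: Ph3P=CHCO2Et, toluene, 80 °C
Reagents that add atoms: ethyl (triphenyl-λ5-phosphanylidene)acetate, CCOC(=O)C=P(c1ccccc1)(c1ccccc1)c1ccccc1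
Why: Wittig olefination with a stabilised ylide, which with aromatic aldehydes gives the E enoate under thermodynamic control of the oxaphosphetane step; no base is present that could touch the aryl halides.

Step 4
Reactants: 4 ethyl (2E)-3-(3-bromo-5-iodo-4-methoxyphenyl)prop-2-enoate
Product: 5 (2E)-3-(3-bromo-5-iodo-4-methoxyphenyl)prop-2-en-1-ol
Conditions: i-Bu2AlH (2.5 equiv), CH2Cl2, −78 °C; aq. potassium sodium tartrate
Reagents that add atoms: none
Why: 1,2-Reduction of an enoate to the allylic alcohol by an aluminium hydride; at low temperature neither the alkene nor the C–I and C–Br bonds are reduced.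

Step 5
Reactants: 5 (2E)-3-(3-bromo-5-iodo-4-methoxyphenyl)prop-2-en-1-ol
Product: 6 (2E)-3-(3-bromo-5-iodo-4-methoxyphenyl)prop-2-en-1-yl methyl carbonate
Conditions: ClCO2Me, pyridine, CH2Cl2, 0 °C
Reagents that add atoms: methyl chloroformate, COC(=O)Cl
Why: O-Acylation of a primary allylic alcohol with a chloroformate; it installs the leaving group that iridium ionises in step 7.

Step 6
Reactants: 7 1-(2,4,6-trihydroxyphenyl)ethan-1-one
Product: 8 1-[2,4-bis(tert-butyldimethylsilyloxy)-6-hydroxyphenyl]ethan-1-one
Conditions: TBSCl (2.1 equiv), imidazole, DMF, 0 °C to rt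
Reagents that add atoms: tert-butyl(chloro)dimethylsilane, CC(C)(C)[Si](C)(C)Cl
Why: Selective O-silylation; the para hydroxyl and one of the two equivalent ortho hydroxyls react, and the remaining ortho hydroxyl is held back by its hydrogen bond to the carbonyl, so only one bis-silyl ether is possible.

Step 7
Reactants: 6 (2E)-3-(3-bromo-5-iodo-4-methoxyphenyl)prop-2-en-1-yl methyl carbonate; 8 1-[2,4-bis(tert-butyldimethylsilyloxy)-6-hydroxyphenyl]ethan-1-one
Product: 10 1-(2-{[(1S)-1-(3-bromo-5-iodo-4-methoxyphenyl)prop-2-en-1-yl]oxy}-4,6-bis(tert-butyldimethylsilyloxy)phenyl)ethan-1-one, via lithium phenoxide 9 (not isolated)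
Conditions: 8, LiN(SiMe3)2 (1.0 equiv), THF, 0 °C; then 6, [Ir(cod)Cl]2 (2 mol%), (Sa,Sc,Sc)-O,O'-(1,1'-binaphthyl-2,2'-diyl) N,N-bis(1-phenylethyl)phosphoramidite (4 mol%, pre-activated with n-PrNH2), THF, 45 °C
Reagents that add atoms: none
Why: Iridium-catalysed enantioselective allylic etherification; the cyclometalated iridium–phosphoramidite complex ionises 6 to a π-allyl species and phenoxide 9 attacks the aryl-bearing terminus on the face away from the metal, giving the branched ether. The (Sa,Sc,Sc) ligand decides which allyl face is bound and so sets the (S) centre that becomes C2; a cinnamyl unit without ortho substituents and with electron-withdrawing halogens is the type that favours the branched product.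

Step 8
Reactants: 10 1-(2-{[(1S)-1-(3-bromo-5-iodo-4-methoxyphenyl)prop-2-en-1-yl]oxy}-4,6-bis(tert-butyldimethylsilyloxy)phenyl)ethan-1-one
Product: 11 tert-butyl{[1-(2-{[(1S)-1-(3-bromo-5-iodo-4-methoxyphenyl)prop-2-en-1-yl]oxy}-4,6-bis(tert-butyldimethylsilyloxy)phenyl)ethenyl]oxy}dimethylsilane
Conditions: TBSOTf, Et3N, CH2Cl2, −78 to 0 °C
Reagents that add atoms: tert-butyldimethylsilyl trifluoromethanesulfonate, CC(C)(C)[Si](C)(C)OS(=O)(=O)C(F)(F)F
Why: Soft enolisation and O-silylation of a methyl ketone, which can enolise on one side only; the amine is present before the silyl triflate so that the 1-arylallyl ether is never exposed to free Lewis acid.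

Step 9
Reactants: 11 tert-butyl{[1-(2-{[(1S)-1-(3-bromo-5-iodo-4-methoxyphenyl)prop-2-en-1-yl]oxy}-4,6-bis(tert-butyldimethylsilyloxy)phenyl)ethenyl]oxy}dimethylsilane
Product: 12 (2S)-2-(3-bromo-5-iodo-4-methoxyphenyl)-4,5,7-tris(tert-butyldimethylsilyloxy)-2H-chromene
Conditions: second-generation Grubbs catalyst RuCl2(=CHPh)(PCy3)(H2IMes) (10 mol%, two portions), 1,4-benzoquinone (20 mol%), degassed toluene (0.005 M), 55 °C, argon sparge
Reagents that add atoms: none
Why: The ruthenium benzylidene should first exchange onto the monosubstituted vinyl group on C2, because the 1,1-disubstituted, electron-rich enol ether initiates far more slowly. The new alkylidene is held within reach of the enol ether, adds to it by [2+2] cycloaddition, and cycloreversion of the ruthenacyclobutane releases the C3=C4 alkene and a ruthenium methylidene, with net loss of ethene. The closest known reaction type is ring-closing metathesis of silyl enol ethers with terminal olefins by second-generation ruthenium carbenes, as used after iridium allylic etherification of phenoxides. Ring C closes as a six-membered ring by alkene metathesis of two terminal methylenes, so the new double bond is endocyclic and C4 keeps its oxygen as a silyl enol ether. No stereocentre is formed; C2 was set in step 7 and is not one of the reacting atoms. The step needs cyclisation to beat cross-metathesis dimerisation, which high dilution and removal of ethene should secure. It also needs the 1-arylallyl aryl ether to survive without double-bond migration, ionisation or Claisen shift; benzoquinone as a hydride scavenger, the moderate temperature and the two halogens that destabilise a benzylic cation on ring B should secure this. Ring B holds no alkene, so no other metathesis pathway is open.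

Step 10
Reactants: 12 (2S)-2-(3-bromo-5-iodo-4-methoxyphenyl)-4,5,7-tris(tert-butyldimethylsilyloxy)-2H-chromene
Product: 13 (2S)-2-(3-bromo-5-iodo-4-methoxyphenyl)-5,7-bis(tert-butyldimethylsilyloxy)-2,3-dihydro-4H-chromen-4-one
Conditions: aq. HCl (1 M), THF, 0 °C
Reagents that add atoms: none
Why: Acid hydrolysis of a silyl enol ether: protonation at C3 gives an oxocarbenium ion stabilised by ring A, and water removes the silyl group to leave the C4 ketone. Aryl silyl ethers hydrolyse much more slowly, and C2 is not involved.

Step 11
Reactants: 13 (2S)-2-(3-bromo-5-iodo-4-methoxyphenyl)-5,7-bis(tert-butyldimethylsilyloxy)-2,3-dihydro-4H-chromen-4-one; 14 2-methylbut-3-yn-2-ol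
Product: 15 (2S)-2-[3-bromo-5-(3-hydroxy-3-methylbut-1-yn-1-yl)-4-methoxyphenyl]-5,7-bis(tert-butyldimethylsilyloxy)-2,3-dihydro-4H-chromen-4-one
Conditions: PdCl2(PPh3)2 (3 mol%), CuI (5 mol%), Et3N, THF, rt
Reagents that add atoms: none
Why: Sonogashira coupling; at room temperature zerovalent palladium inserts into C–I much faster than into C–Br, so only the iodide is replaced, and the amine is too weak a base at this temperature to open ring C.

Step 12
Reactants: 15 (2S)-2-[3-bromo-5-(3-hydroxy-3-methylbut-1-yn-1-yl)-4-methoxyphenyl]-5,7-bis(tert-butyldimethylsilyloxy)-2,3-dihydro-4H-chromen-4-one; 16 tributyl(3-methylbut-2-en-1-yl)stannane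
Product: 17 (2S)-5,7-bis(tert-butyldimethylsilyloxy)-2-[3-(3-hydroxy-3-methylbut-1-yn-1-yl)-4-methoxy-5-(3-methylbut-2-en-1-yl)phenyl]-2,3-dihydro-4H-chromen-4-one
Conditions: Pd(PPh3)4 (10 mol%), DMF, 90 °C
Reagents that add atoms: none
Why: Migita–Kosugi–Stille coupling of an aryl bromide with an allylic stannane; reductive elimination from the aryl(allyl)palladium intermediate at the less substituted allyl terminus should give the linear prenyl arene. The conditions are neutral, so the silyl ethers and the C2 centre are not at risk.

Step 13
Reactants: 17 (2S)-5,7-bis(tert-butyldimethylsilyloxy)-2-[3-(3-hydroxy-3-methylbut-1-yn-1-yl)-4-methoxy-5-(3-methylbut-2-en-1-yl)phenyl]-2,3-dihydro-4H-chromen-4-one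
Product: 18 (2S)-5,7-bis(tert-butyldimethylsilyloxy)-2-{3-[(1Z)-3-hydroxy-3-methylbut-1-en-1-yl]-4-methoxy-5-(3-methylbut-2-en-1-yl)phenyl}-2,3-dihydro-4H-chromen-4-one
Conditions: H2 (1 atm), Pd/CaCO3 poisoned with Pb(OAc)2 (Lindlar catalyst), quinoline, EtOAc, rt
Reagents that add atoms: none
Why: Lindlar semihydrogenation; both hydrogens are delivered to the same face of the alkyne on the poisoned palladium surface, giving the Z alkene, while the trisubstituted prenyl alkene and the ketone are not reduced on this catalyst.

Step 14
Reactants: 18 (2S)-5,7-bis(tert-butyldimethylsilyloxy)-2-{3-[(1Z)-3-hydroxy-3-methylbut-1-en-1-yl]-4-methoxy-5-(3-methylbut-2-en-1-yl)phenyl}-2,3-dihydro-4H-chromen-4-one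
Product: 19 (2S)-5,7-dihydroxy-2-{3-[(1Z)-3-hydroxy-3-methylbut-1-en-1-yl]-4-methoxy-5-(3-methylbut-2-en-1-yl)phenyl}-2,3-dihydro-4H-chromen-4-one (CNP0223123.2)
Conditions: Bu4NF, AcOH (1:1), THF, 0 °C
Reagents that add atoms: none
Why: Fluoride-mediated cleavage of aryl silyl ethers; acetic acid protonates each phenoxide as it forms, so the medium never becomes basic enough for E1cB opening of ring C, and it is far too weak an acid to ionise the tertiary allylic alcohol.

## Compound list

1 | 3-bromo-4-hydroxybenzaldehyde | O=Cc1ccc(O)c(Br)c1 | starting material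
2 | 3-bromo-4-hydroxy-5-iodobenzaldehyde | O=Cc1cc(Br)c(O)c(I)c1 | intermediate
3 | 3-bromo-5-iodo-4-methoxybenzaldehyde | COc1c(Br)cc(C=O)cc1I | intermediate
4 | ethyl (2E)-3-(3-bromo-5-iodo-4-methoxyphenyl)prop-2-enoate | CCOC(=O)/C=C/c1cc(Br)c(OC)c(I)c1 | intermediate
5 | (2E)-3-(3-bromo-5-iodo-4-methoxyphenyl)prop-2-en-1-ol | OC/C=C/c1cc(Br)c(OC)c(I)c1 | intermediate
6 | (2E)-3-(3-bromo-5-iodo-4-methoxyphenyl)prop-2-en-1-yl methyl carbonate | COC(=O)OC/C=C/c1cc(Br)c(OC)c(I)c1 | intermediate
7 | 1-(2,4,6-trihydroxyphenyl)ethan-1-one (2,4,6-trihydroxyacetophenone) | CC(=O)c1c(O)cc(O)cc1O | starting material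
8 | 1-[2,4-bis(tert-butyldimethylsilyloxy)-6-hydroxyphenyl]ethan-1-one | CC(=O)c1c(O)cc(O[Si](C)(C)C(C)(C)C)cc1O[Si](C)(C)C(C)(C)C | intermediate
9 | lithium 2-acetyl-3,5-bis(tert-butyldimethylsilyloxy)phenolate | [Li+].CC(=O)c1c([O-])cc(O[Si](C)(C)C(C)(C)C)cc1O[Si](C)(C)C(C)(C)C | intermediate (not isolated)
10 | 1-(2-{[(1S)-1-(3-bromo-5-iodo-4-methoxyphenyl)prop-2-en-1-yl]oxy}-4,6-bis(tert-butyldimethylsilyloxy)phenyl)ethan-1-one | COc1c(Br)cc([C@@H](Oc2cc(O[Si](C)(C)C(C)(C)C)cc(O[Si](C)(C)C(C)(C)C)c2C(C)=O)C=C)cc1I | intermediate
11 | tert-butyl{[1-(2-{[(1S)-1-(3-bromo-5-iodo-4-methoxyphenyl)prop-2-en-1-yl]oxy}-4,6-bis(tert-butyldimethylsilyloxy)phenyl)ethenyl]oxy}dimethylsilane | COc1c(Br)cc([C@@H](Oc2cc(O[Si](C)(C)C(C)(C)C)cc(O[Si](C)(C)C(C)(C)C)c2C(=C)O[Si](C)(C)C(C)(C)C)C=C)cc1I | intermediate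
12 | (2S)-2-(3-bromo-5-iodo-4-methoxyphenyl)-4,5,7-tris(tert-butyldimethylsilyloxy)-2H-chromene | COc1c(Br)cc([C@@H]2C=C(O[Si](C)(C)C(C)(C)C)c3c(O[Si](C)(C)C(C)(C)C)cc(O[Si](C)(C)C(C)(C)C)cc3O2)cc1I | intermediate
13 | (2S)-2-(3-bromo-5-iodo-4-methoxyphenyl)-5,7-bis(tert-butyldimethylsilyloxy)-2,3-dihydro-4H-chromen-4-one | COc1c(Br)cc([C@@H]2CC(=O)c3c(O[Si](C)(C)C(C)(C)C)cc(O[Si](C)(C)C(C)(C)C)cc3O2)cc1I | intermediate
14 | 2-methylbut-3-yn-2-ol | CC(C)(O)C#C | starting material
15 | (2S)-2-[3-bromo-5-(3-hydroxy-3-methylbut-1-yn-1-yl)-4-methoxyphenyl]-5,7-bis(tert-butyldimethylsilyloxy)-2,3-dihydro-4H-chromen-4-one | COc1c(Br)cc([C@@H]2CC(=O)c3c(O[Si](C)(C)C(C)(C)C)cc(O[Si](C)(C)C(C)(C)C)cc3O2)cc1C#CC(C)(C)O | intermediate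
16 | tributyl(3-methylbut-2-en-1-yl)stannane | CCCC[Sn](CCCC)(CCCC)CC=C(C)C | starting material
17 | (2S)-5,7-bis(tert-butyldimethylsilyloxy)-2-[3-(3-hydroxy-3-methylbut-1-yn-1-yl)-4-methoxy-5-(3-methylbut-2-en-1-yl)phenyl]-2,3-dihydro-4H-chromen-4-one | COc1c(CC=C(C)C)cc([C@@H]2CC(=O)c3c(O[Si](C)(C)C(C)(C)C)cc(O[Si](C)(C)C(C)(C)C)cc3O2)cc1C#CC(C)(C)O | intermediate
18 | (2S)-5,7-bis(tert-butyldimethylsilyloxy)-2-{3-[(1Z)-3-hydroxy-3-methylbut-1-en-1-yl]-4-methoxy-5-(3-methylbut-2-en-1-yl)phenyl}-2,3-dihydro-4H-chromen-4-one | COc1c(/C=C\C(C)(C)O)cc([C@@H]2CC(=O)c3c(O[Si](C)(C)C(C)(C)C)cc(O[Si](C)(C)C(C)(C)C)cc3O2)cc1CC=C(C)C | intermediate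
19 | (2S)-5,7-dihydroxy-2-{3-[(1Z)-3-hydroxy-3-methylbut-1-en-1-yl]-4-methoxy-5-(3-methylbut-2-en-1-yl)phenyl}-2,3-dihydro-4H-chromen-4-one | COc1c(/C=C\C(C)(C)O)cc([C@@H]2CC(=O)c3c(O)cc(O)cc3O2)cc1CC=C(C)C | target

## Step count and least certain steps

Total step count: 14. Longest linear sequence: 13 steps (from 1 through steps 1 to 5 and 7 to 14); the ring A branch adds step 6.

Step 9 (key step). The most likely failure is slow ring closure. The enol ether is 1,1-disubstituted and flanked on both sides, and the C4 and C5 silyloxy groups come into peri contact in the product. Slow closure would let intermolecular metathesis of the vinyl groups and ruthenium hydride migration of the vinyl double bond towards C2 take over. The fallback closes ring C at C4–C4a by acylation instead of at C3–C4 by metathesis; it sets out from 6 and comes back at 13. Benzene-1,3,5-triol is silylated twice (TBSCl, imidazole) to 3,5-bis(tert-butyldimethylsilyloxy)phenol F1. Its lithium salt is etherified with 6 under the iridium conditions of step 7 to give (S)-1-(3-bromo-5-iodo-4-methoxyphenyl)prop-2-en-1-yl 3,5-bis(tert-butyldimethylsilyloxy)phenyl ether F2; this phenoxide is more nucleophilic and symmetric. Hydroboration with 9-BBN and oxidation with NaBO3·4H2O give (3S)-3-(3-bromo-5-iodo-4-methoxyphenyl)-3-[3,5-bis(tert-butyldimethylsilyloxy)phenoxy]propan-1-ol F3. TEMPO with PhI(OAc)2 in aqueous MeCN gives (3S)-3-(3-bromo-5-iodo-4-methoxyphenyl)-3-[3,5-bis(tert-butyldimethylsilyloxy)phenoxy]propanoic acid F4. Trifluoroacetic anhydride in CH2Cl2 at 0 °C then forms the mixed anhydride, which acylates the activated ring at one of the two equivalent positions ortho to the ether oxygen (intramolecular Friedel–Crafts acylation) to give 13.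

Step 7. Two things are most likely to go wrong. The chelated acyl phenoxide 9 is a weak nucleophile and a good leaving group, so the catalyst may re-ionise the product ether, eroding the branched-to-linear ratio and enantiopurity. Methoxide released from the carbonate may also transfer silyl groups between phenol oxygens. The fallback lets a strong oxygen nucleophile meet the iridium allyl and makes the aryl ether bond by displacement; it sets out from 6 and comes back at 10. Compound 6 is etherified with KOSiEt3 using [Ir(cod)Cl]2 and the (Ra,Rc,Rc) enantiomer of the ligand to give {[(1R)-1-(3-bromo-5-iodo-4-methoxyphenyl)prop-2-en-1-yl]oxy}triethylsilane F5. Buffered fluoride (Bu4NF, AcOH) releases (1R)-1-(3-bromo-5-iodo-4-methoxyphenyl)prop-2-en-1-ol F6. A Mitsunobu reaction of F6 with phenol 8 (PPh3, DIAD, toluene, 0 °C) then proceeds with inversion to give 10.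

Step 12. The likely failures are transfer of the prenyl group through its γ terminus, giving the 1,1-dimethylallyl isomer, and slow oxidative addition at the bromide flanked by the methoxy group, leaving time for protodestannylation. The fallback builds the prenyl group by allylation and cross-metathesis and exchanges the roles of the two halogens, which the symmetry of ring B allows; it sets out from 13 and comes back at 17. Allyltributylstannane with Pd(PPh3)4 in toluene at 80 °C reacts at the iodide to give (2S)-2-[3-bromo-4-methoxy-5-(prop-2-en-1-yl)phenyl]-5,7-bis(tert-butyldimethylsilyloxy)-2,3-dihydro-4H-chromen-4-one F7. Cross-metathesis with excess 2-methylbut-2-ene and second-generation Grubbs catalyst RuCl2(=CHPh)(PCy3)(H2IMes) gives (2S)-2-[3-bromo-4-methoxy-5-(3-methylbut-2-en-1-yl)phenyl]-5,7-bis(tert-butyldimethylsilyloxy)-2,3-dihydro-4H-chromen-4-one F8. Sonogashira coupling of the remaining bromide with 14 (Pd(PPh3)4, CuI, i-Pr2NH, DMF, 70 °C) gives 17.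

Step 13. The likely failures are over-reduction to the saturated chain, Z to E drift on the catalyst surface, and stalling through poisoning by tin residues from step 12. The fallback brings the Z alkene in ready-made by cross-coupling with retention; it sets out from 13 and 14 and comes back at 18. Kinetically controlled radical hydrostannation of 14 (Bu3SnH, Et3B, air, toluene, low temperature; anti addition) gives (3Z)-2-methyl-4-(tributylstannyl)but-3-en-2-ol F9. Stille coupling of F9 at the iodide of 13 (Pd2(dba)3, AsPh3, CuI, DMF, rt) gives (2S)-2-{3-bromo-5-[(1Z)-3-hydroxy-3-methylbut-1-en-1-yl]-4-methoxyphenyl}-5,7-bis(tert-butyldimethylsilyloxy)-2,3-dihydro-4H-chromen-4-one F10. Stille coupling of F10 with 16 under the conditions of step 12 gives 18.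

## Further compounds

F1 | step 9 | 3,5-bis(tert-butyldimethylsilyloxy)phenol | Oc1cc(O[Si](C)(C)C(C)(C)C)cc(O[Si](C)(C)C(C)(C)C)c1
F2 | step 9 | (S)-1-(3-bromo-5-iodo-4-methoxyphenyl)prop-2-en-1-yl 3,5-bis(tert-butyldimethylsilyloxy)phenyl ether | COc1c(Br)cc([C@@H](Oc2cc(O[Si](C)(C)C(C)(C)C)cc(O[Si](C)(C)C(C)(C)C)c2)C=C)cc1I
F3 | step 9 | (3S)-3-(3-bromo-5-iodo-4-methoxyphenyl)-3-[3,5-bis(tert-butyldimethylsilyloxy)phenoxy]propan-1-ol | COc1c(Br)cc([C@@H](Oc2cc(O[Si](C)(C)C(C)(C)C)cc(O[Si](C)(C)C(C)(C)C)c2)CCO)cc1I
F4 | step 9 | (3S)-3-(3-bromo-5-iodo-4-methoxyphenyl)-3-[3,5-bis(tert-butyldimethylsilyloxy)phenoxy]propanoic acid | COc1c(Br)cc([C@@H](Oc2cc(O[Si](C)(C)C(C)(C)C)cc(O[Si](C)(C)C(C)(C)C)c2)CC(=O)O)cc1I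
F5 | step 7 | {[(1R)-1-(3-bromo-5-iodo-4-methoxyphenyl)prop-2-en-1-yl]oxy}triethylsilane | COc1c(Br)cc([C@H](O[Si](CC)(CC)CC)C=C)cc1I
F6 | step 7 | (1R)-1-(3-bromo-5-iodo-4-methoxyphenyl)prop-2-en-1-ol | COc1c(Br)cc([C@H](O)C=C)cc1I
F7 | step 12 | (2S)-2-[3-bromo-4-methoxy-5-(prop-2-en-1-yl)phenyl]-5,7-bis(tert-butyldimethylsilyloxy)-2,3-dihydro-4H-chromen-4-one | COc1c(Br)cc([C@@H]2CC(=O)c3c(O[Si](C)(C)C(C)(C)C)cc(O[Si](C)(C)C(C)(C)C)cc3O2)cc1CC=C
F8 | step 12 | (2S)-2-[3-bromo-4-methoxy-5-(3-methylbut-2-en-1-yl)phenyl]-5,7-bis(tert-butyldimethylsilyloxy)-2,3-dihydro-4H-chromen-4-one | COc1c(Br)cc([C@@H]2CC(=O)c3c(O[Si](C)(C)C(C)(C)C)cc(O[Si](C)(C)C(C)(C)C)cc3O2)cc1CC=C(C)C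
F9 | step 13 | (3Z)-2-methyl-4-(tributylstannyl)but-3-en-2-ol | CCCC[Sn](CCCC)(CCCC)/C=C\C(C)(C)O
F10 | step 13 | (2S)-2-{3-bromo-5-[(1Z)-3-hydroxy-3-methylbut-1-en-1-yl]-4-methoxyphenyl}-5,7-bis(tert-butyldimethylsilyloxy)-2,3-dihydro-4H-chromen-4-one | COc1c(Br)cc([C@@H]2CC(=O)c3c(O[Si](C)(C)C(C)(C)C)cc(O[Si](C)(C)C(C)(C)C)cc3O2)cc1/C=C\C(C)(C)O
A1 | alternative 1 | 6-bromo-8-(3-methylbut-2-en-1-yl)-2H-chromen-2-one | O=C1C=Cc2cc(Br)cc(CC=C(C)C)c2O1
A2 | alternative 1 | 5-bromo-2-[(2-methylbut-3-en-2-yl)oxy]benzaldehyde | O=Cc1cc(Br)ccc1OC(C)(C)C=C
A3 | alternative 1 | 4-bromo-2-[(1Z)-3-hydroxy-3-methylbut-1-en-1-yl]-6-(3-methylbut-2-en-1-yl)phenol | CC(C)=CCc1cc(Br)cc(/C=C\C(C)(C)O)c1O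
A4 | alternative 2 | (2S)-2-(3-bromo-5-iodo-4-methoxyphenyl)-5,7-dihydroxy-2,3-dihydro-4H-chromen-4-one | COc1c(Br)cc([C@@H]2CC(=O)c3c(O)cc(O)cc3O2)cc1I
A5 | alternative 2 | (2S)-2-(3-bromo-5-iodo-4-methoxyphenyl)-6-[(2,2-dimethyl-4-oxo-4H-1,3-dioxin-6-yl)methyl]-2,3-dihydro-4H-pyran-4-one | COc1c(Br)cc([C@@H]2CC(=O)C=C(CC3=CC(=O)OC(C)(C)O3)O2)cc1I
A6 | alternative 3 | 2-[3-bromo-4-methoxy-5-(3-methylbut-2-en-1-yl)phenyl]-5,7-bis(methoxymethoxy)-4H-chromen-4-one | COc1c(Br)cc(C2=CC(=O)c3c(OCOC)cc(OCOC)cc3O2)cc1CC=C(C)C
A7 | alternative 3 | 2-iodo-3,5-bis(methoxymethoxy)phenol | COCOc1cc(O)c(I)c(OCOC)c1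
A8 | alternative 3 | 1-bromo-5-ethynyl-2-methoxy-3-(3-methylbut-2-en-1-yl)benzene | COc1c(Br)cc(C#C)cc1CC=C(C)C
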